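**Plan**

Numbering: ring A is the benzene ring, C1 bearing the side chain, C2 OH, C3 OMe, C5 OH. The side chain is C1'–C13', with the acetoxy group on C2'.

- Retrosynthesis: the two phenols are masked as aryl acetates. C2' is then cut at C2'–C3' and at its O–acetyl bond, giving arylacetaldehyde 6 (C1'–C2'), acetyl bromide 7 and 1-undecene 8 (C3'–C13'). Aldehyde 6 goes back through an allyl group and a quinone to o-eugenol 1.
- Forward: ring A is bought complete. The C5 oxygen is added by phenol oxidation, the quinone is reductively acetylated, the allyl group is cut to the aldehyde, the C11 chain and the acetate are joined in one operation, and the aryl acetates are removed.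
- Enabling feature: C2' carries an acyloxy oxygen between two similar CH2 groups (benzylic C1' and aliphatic C3'). As a planar α-acetoxy radical at C2', the ester carbonyl can bind nickel and so set the face of C2'–C3' bond formation.
- Stereochemistry: the only stereocenter, C2' (R), is set by a chiral bis(oxazoline)–nickel catalyst in step 4 and is not touched afterwards.

Key step: step 4

Assumption: the sense of induction of a given bis(oxazoline) enantiomer (L*, for instance 2,2'-isopropylidenebis(4-benzyl-2-oxazoline) in its (S,S) or (R,R) form) on this arylmethyl-substituted radical is to be assigned in a first run; both ligand enantiomers are available, so the (R) configuration at C2' is accessible either way.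

**Route**

Step 1
Reactants: 1 o-eugenol (2-allyl-6-methoxyphenol)
Product: 2 2-allyl-6-methoxy-1,4-benzoquinone
Conditions: (KSO3)2NO (2.2 equiv), KH2PO4 buffer, H2O/acetone, 0 °C → rt
Reagents that add atoms: potassium nitrosodisulfonate (Fremy's salt), [K+].[K+].[O]N(S(=O)(=O)[O-])S(=O)(=O)[O-]
Why: Teuber oxidation, in which the nitroxyl radical removes the phenolic hydrogen and a second equivalent delivers oxygen to the free para position C5, should give the p-quinone while the allyl and methoxy groups are left alone by this one-electron oxidant.

Step 2
Reactants: 2 2-allyl-6-methoxy-1,4-benzoquinone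
Product: 4 2-allyl-6-methoxy-1,4-phenylene diacetate, via 2-allyl-6-methoxyhydroquinone 3 (not isolated)
Conditions: Zn dust, Ac2O, AcOH, NaOAc, 0 °C → rt
Reagents that add atoms: acetic anhydride, CC(=O)OC(C)=O
Why: Reductive acetylation, in which zinc in acetic acid reduces the quinone and the air-sensitive hydroquinone is trapped at once by Ac2O/NaOAc (the acetic acid consumed is returned in the acylation), should give the stable diacetate without touching the isolated terminal alkene.

Step 3
Reactants: 4 2-allyl-6-methoxy-1,4-phenylene diacetate
Product: 6 2-(2,5-diacetoxy-3-methoxyphenyl)acetaldehyde, via secondary ozonide 5 (not isolated)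
Conditions: O3, CH2Cl2, −78 °C (Sudan Red 7B end point); then PPh3, −78 °C → rt; rapid silica filtration, used at once
Reagents that add atoms: ozone, [O-][O+]=O
Why: Ozonolysis with reductive work-up should cleave the terminal alkene much faster than ozone attacks ring A, which two acyloxy groups deactivate, and PPh3 reduces the ozonide to the aldehyde under neutral conditions that spare the enolisable arylacetaldehyde.

Step 4
Reactants: 6 2-(2,5-diacetoxy-3-methoxyphenyl)acetaldehyde; 7 acetyl bromide; 8 1-undecene
Product: 10 (R)-1-(2,5-diacetoxy-3-methoxyphenyl)tridecan-2-yl acetate, via racemic 1-bromoalkyl acetate 9 (not isolated)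
Conditions: AcBr (1.05 equiv), toluene, 0 °C; then 1-undecene (2 equiv), NiBr2·glyme (10 mol %), chiral bis(oxazoline) L* (12 mol %), (EtO)2MeSiH, K3PO4·H2O, Et2O/DMA, 0 °C → rt
Reagents that add atoms: none
Why: Acetyl bromide adds across the carbonyl group of 6 to give the racemic bromide 9, from which a monovalent nickel complex abstracts bromine to leave a planar α-acetoxy radical at C2', while a nickel hydride generated from NiBr2·glyme, the ligand, the silane and the phosphate base inserts 8 with anti-Markovnikov sense to give an undecylnickel species of divalent nickel that captures the radical and then forms C2'–C3' by reductive elimination from trivalent nickel. The closest known reaction type is the nickel-hydride-catalysed enantioconvergent coupling of racemic 1-haloalkyl esters with olefins and a hydrosilane, including its one-pot form that starts from an aldehyde and an acyl bromide. No ring is closed in this step. The new stereocenter C2' is controlled by the chiral bis(oxazoline) ligand on nickel: both enantiomers of 9 give the same radical, and the catalyst is expected to bind it with the acetate carbonyl oxygen on nickel, so that the acyloxy group and not the two CH2 arms defines the face of bond formation. The step needs linear regioselectivity in the hydrometalation, which the unbranched terminal alkene of 8 secures, and coupling that outruns loss of HBr from 9 toward the conjugated enol acetate, which the low temperature and the weak, sparingly soluble base favour. The aryl acetates and the methyl ether on ring A are inert to the catalyst, and partial loss of an aryl acetate would be of no consequence because both are removed in step 5.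

Step 5
Reactants: 10 (R)-1-(2,5-diacetoxy-3-methoxyphenyl)tridecan-2-yl acetate
Product: 11 (R)-1-(2,5-dihydroxy-3-methoxyphenyl)tridecan-2-yl acetate (CNP0331604.1)
Conditions: pyrrolidine (2.5 equiv), degassed CH2Cl2, 0 °C, argon; cold dilute aqueous HCl/Na2S2O4 work-up
Reagents that add atoms: none
Why: Chemoselective aminolysis should remove only the two aryl acetates, which are activated esters with a phenoxide leaving group and react with a secondary amine far faster than the secondary alkyl acetate at C2', whose configuration is not involved.

**Compound list**

1 | o-eugenol (2-allyl-6-methoxyphenol) | C=CCc1cccc(OC)c1O | starting material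
2 | 2-allyl-6-methoxy-1,4-benzoquinone | C=CCC1=CC(=O)C=C(OC)C1=O | intermediate
3 | 2-allyl-6-methoxyhydroquinone (2-allyl-6-methoxybenzene-1,4-diol) | C=CCc1cc(O)cc(OC)c1O | intermediate (not isolated)
4 | 2-allyl-6-methoxy-1,4-phenylene diacetate | C=CCc1cc(OC(C)=O)cc(OC)c1OC(C)=O | intermediate
5 | secondary ozonide, 3-[(2,5-diacetoxy-3-methoxyphenyl)methyl]-1,2,4-trioxolane | CC(=O)Oc1cc(CC2OCOO2)c(OC(C)=O)c(OC)c1 | intermediate (not isolated)
6 | 2-(2,5-diacetoxy-3-methoxyphenyl)acetaldehyde | O=CCc1cc(OC(C)=O)cc(OC)c1OC(C)=O | intermediate
7 | acetyl bromide | CC(Br)=O | starting material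
8 | 1-undecene | C=CCCCCCCCCC | starting material
9 | rac-1-bromo-2-(2,5-diacetoxy-3-methoxyphenyl)ethyl acetate | CC(=O)OC(Br)Cc1cc(OC(C)=O)cc(OC)c1OC(C)=O | intermediate (not isolated)
10 | (R)-1-(2,5-diacetoxy-3-methoxyphenyl)tridecan-2-yl acetate | CCCCCCCCCCC[C@H](Cc1cc(OC(C)=O)cc(OC)c1OC(C)=O)OC(C)=O | intermediate
11 | (R)-1-(2,5-dihydroxy-3-methoxyphenyl)tridecan-2-yl acetate (CNP0331604.1) | CCCCCCCCCCC[C@H](Cc1cc(O)cc(OC)c1O)OC(C)=O | target

**Step count and risks**

Total step count: 5. Longest linear sequence: 5 steps (1 → 2 → 4 → 6 → 10 → 11); 7 and 8 are bought.

Steps most likely to fail: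

1. Step 4. The bromide 9 may lose HBr toward the conjugated enol acetate under the basic conditions, the nickel hydride may reduce the C–Br bond, or the arylmethyl arm may erode facial selectivity at the radical. The fallback removes base, silane and nickel hydride by changing the nucleophile. It sets out from 6 and 7: bromide 9 is formed in toluene at 0 °C and freed of volatiles. It is then coupled, under NiBr2·glyme and the same chiral bis(oxazoline) in THF/DMA at −10 to 0 °C, with undecylzinc bromide F1, made from commercial 1-bromoundecane, zinc dust and catalytic iodine in DMA. This enantioconvergent Negishi coupling comes back to the route at 10.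

2. Step 5. The freed hydroquinone may autoxidise in the presence of the amine and then add pyrrolidine as the quinone, or the C2' acetate may be lost through acyl transfer to the neighbouring C2 phenol followed by aminolysis. The fallback changes the phenol protection to benzyl ethers so that the last step is a neutral hydrogenolysis. It sets out from quinone 2, which is reduced with aqueous Na2S2O4 to hydroquinone 3 and benzylated (BnBr, K2CO3, degassed DMF) to 1-allyl-2,5-bis(benzyloxy)-3-methoxybenzene F2. Lemieux–Johnson cleavage (catalytic OsO4, NaIO4, 2,6-lutidine, dioxane/H2O) through 3-[2,5-bis(benzyloxy)-3-methoxyphenyl]propane-1,2-diol F3 gives 2-[2,5-bis(benzyloxy)-3-methoxyphenyl]acetaldehyde F4. Treatment with 7 gives rac-1-bromo-2-[2,5-bis(benzyloxy)-3-methoxyphenyl]ethyl acetate F5, which is coupled with 8 under the conditions of step 4 to give (R)-1-[2,5-bis(benzyloxy)-3-methoxyphenyl]tridecan-2-yl acetate F6. Hydrogenolysis (H2, Pd/C, EtOAc) then comes back to the route at the target 11.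

3. Step 3. Ozone may over-oxidise ring A once the alkene is consumed, and the arylacetaldehyde may self-condense or enolise during work-up and purification. The fallback replaces ozone by an osmium-based cleavage. It sets out from 4, which is dihydroxylated and cleaved in one pot (catalytic OsO4, NaIO4, 2,6-lutidine, dioxane/H2O) through 3-(2,5-diacetoxy-3-methoxyphenyl)propane-1,2-diol F7, the diol being cut as it forms so that acyl transfer from the C2 acetate has little time to occur. It comes back to the route at aldehyde 6.

**Further compounds**

F1 | step 4 | undecylzinc bromide | CCCCCCCCCCC[Zn]Br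
F2 | step 5 | 1-allyl-2,5-bis(benzyloxy)-3-methoxybenzene | C=CCc1cc(OCc2ccccc2)cc(OC)c1OCc1ccccc1
F3 | step 5 | 3-[2,5-bis(benzyloxy)-3-methoxyphenyl]propane-1,2-diol | OCC(O)Cc1cc(OCc2ccccc2)cc(OC)c1OCc1ccccc1
F4 | step 5 | 2-[2,5-bis(benzyloxy)-3-methoxyphenyl]acetaldehyde | O=CCc1cc(OCc2ccccc2)cc(OC)c1OCc1ccccc1
F5 | step 5 | rac-1-bromo-2-[2,5-bis(benzyloxy)-3-methoxyphenyl]ethyl acetate | CC(=O)OC(Br)Cc1cc(OCc2ccccc2)cc(OC)c1OCc1ccccc1
F6 | step 5 | (R)-1-[2,5-bis(benzyloxy)-3-methoxyphenyl]tridecan-2-yl acetate | CCCCCCCCCCC[C@H](Cc1cc(OCc2ccccc2)cc(OC)c1OCc1ccccc1)OC(C)=O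
F7 | step 3 | 3-(2,5-diacetoxy-3-methoxyphenyl)propane-1,2-diol | OCC(O)Cc1cc(OC(C)=O)cc(OC)c1OC(C)=O
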